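**Retrosynthetic overview**
- The strategy rests on ring B being a benzene with aryloxy on C1, hydroxyl on C2, the quaternary carbon on C3 and three adjacent CH at C4–C6. This is the pattern left when a 3-aryloxy-2-pyrone takes up an O-silyl ynol ether across C3/C6 and loses CO2, so ring B is cut at C1–C2 and C3–C4.
- The diaryl ether oxygen is therefore installed before ring B exists, by C–O coupling of a ring A phenol with 3-bromo-2-pyrone.
- Both quaternary centres come from farnesyl diethyl phosphate by copper-catalysed SN2' substitution: aryl transfer gives the (R) centre, alkynyl transfer with the mirror-image ligand gives the (S) centre.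
- Ring order: ring A is bought (5-bromo-1,2,3-trimethoxybenzene) and its three oxygens are differentiated by one silylene on the C2-symmetric pyrogallol; the pyrone ring is bought; ring B is formed last, then fluoride frees the three phenols.

Key step: step 11

Assumption: L denotes the enantiomer of the chiral sulfonate-bearing imidazolinium salt (1,2-diphenylethylenediamine backbone) whose NHC–copper catalyst delivers a carbon nucleophile to the face of the farnesyl phosphate that gives the (R) aryl centre; alkynyl transfer is taken to follow the same facial preference, so ent-L is used for the (S) centre, and both assignments are to be checked on the first runs.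

**Route**

Step 1
Reactants: 1 (2E,6E)-farnesol
Product: 2 (2E,6E)-farnesyl diethyl phosphate
Conditions: ClP(O)(OEt)2, Et3N, DMAP (cat.), CH2Cl2, 0 °C
Reagents that add atoms: diethyl chlorophosphate, CCOP(=O)(Cl)OCC
Why: O-phosphorylation of the primary allylic alcohol under amine base leaves the three alkenes untouched and installs the leaving group needed for copper-catalysed allylic substitution.

Step 2
Reactants: 3 5-bromo-1,2,3-trimethoxybenzene
Product: 4 5-bromobenzene-1,2,3-triol
Conditions: BBr3, CH2Cl2, −78 °C → rt; H2O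
Reagents that add atoms: none
Why: Lewis-acid cleavage of the three aryl methyl ethers is done here, before any acid-sensitive polyene is present.

Step 3
Reactants: 4 5-bromobenzene-1,2,3-triol
Product: 5 5-bromo-1,2,3-tris(tert-butyldimethylsilyloxy)benzene
Conditions: TBSCl, imidazole, DMAP (cat.), DMF, rt
Reagents that add atoms: tert-butyldimethylsilyl chloride, CC(C)(C)[Si](C)(C)Cl
Why: Imidazole-promoted silyl ether formation gives phenol protection that tolerates organolithium and organoaluminium reagents and, lying meta and para to bromine, cannot undergo retro-Brook migration after metalation.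

Step 4
Reactants: 5 5-bromo-1,2,3-tris(tert-butyldimethylsilyloxy)benzene; 2 (2E,6E)-farnesyl diethyl phosphate
Product: 8 1,2,3-tris(tert-butyldimethylsilyloxy)-5-[(3R,6E)-3,7,11-trimethyldodeca-1,6,10-trien-3-yl]benzene, via aryllithium 6 (not isolated), via diethyl(aryl)aluminium 7 (not isolated)
Conditions: n-BuLi, Et2O, −78 °C; Et2AlCl, −78 °C → rt; then 2, L (3 mol%, pre-stirred with Ag2O), CuCl2·2H2O (6 mol%), THF, −30 °C
Reagents that add atoms: none
Why: Bromine–lithium exchange and transmetalation give an aryl(diethyl)aluminium that transfers only its aryl group in an NHC–copper-catalysed enantioselective allylic substitution, which should go SN2' at the trisubstituted alkene of 2 to build the quaternary carbon, with the (R) configuration set by the catalyst from L discriminating the faces of the E-alkene.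

Step 5
Reactants: 8 1,2,3-tris(tert-butyldimethylsilyloxy)-5-[(3R,6E)-3,7,11-trimethyldodeca-1,6,10-trien-3-yl]benzene
Product: 9 5-[(3R,6E)-3,7,11-trimethyldodeca-1,6,10-trien-3-yl]benzene-1,2,3-triol
Conditions: TBAF, AcOH, THF (degassed), 0 °C
Reagents that add atoms: none
Why: Fluoride-mediated cleavage of aryl silyl ethers is fast at 0 °C, and the acetic acid buffer under argon should release the oxidation-prone pyrogallol without affecting the alkenes.

Step 6
Reactants: 9 5-[(3R,6E)-3,7,11-trimethyldodeca-1,6,10-trien-3-yl]benzene-1,2,3-triol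
Product: 10 2,2-di-tert-butyl-6-[(3R,6E)-3,7,11-trimethyldodeca-1,6,10-trien-3-yl]-1,3,2-benzodioxasilol-4-ol
Conditions: t-Bu2Si(OTf)2 (1.0 equiv), 2,6-lutidine, CH2Cl2, −78 → 0 °C
Reagents that add atoms: di-tert-butylsilyl bis(trifluoromethanesulfonate), CC(C)(C)[Si](OS(=O)(=O)C(F)(F)F)(OS(=O)(=O)C(F)(F)F)C(C)(C)C
Why: Cyclic silylene formation bridges two adjacent phenols as a five-membered dioxasilole, and because the 5-substituted pyrogallol has a twofold axis through C2 and C5 either neighbouring pair gives the same compound with exactly one free phenol.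

Step 7
Reactants: 10 2,2-di-tert-butyl-6-[(3R,6E)-3,7,11-trimethyldodeca-1,6,10-trien-3-yl]-1,3,2-benzodioxasilol-4-ol; 11 3-bromo-2H-pyran-2-one
Product: 12 3-({2,2-di-tert-butyl-6-[(3R,6E)-3,7,11-trimethyldodeca-1,6,10-trien-3-yl]-1,3,2-benzodioxasilol-4-yl}oxy)-2H-pyran-2-one
Conditions: Pd(OAc)2 (5 mol%), t-BuXPhos (10 mol%), K3PO4, toluene, 80 °C
Reagents that add atoms: none
Why: Palladium-catalysed C–O cross-coupling (Buchwald–Hartwig etherification) should proceed by easy oxidative addition into the electron-poor C3–Br bond and phenoxide reductive elimination promoted by the bulky biarylphosphine, while insoluble K3PO4 in toluene keeps free phenoxide low enough to spare the lactone and the silylene.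

Step 8
Reactants: 13 trimethylsilylacetylene; 2 (2E,6E)-farnesyl diethyl phosphate
Product: 15 trimethyl[(3S,6E)-3-ethenyl-3,7,11-trimethyldodeca-6,10-dien-1-yn-1-yl]silane, via diisobutyl(silylethynyl)aluminium 14 (not isolated)
Conditions: i-Bu2AlH, Et3N (5 mol%), hexanes, 22–50 °C; then 2, ent-L (3 mol%, pre-stirred with Ag2O), CuCl2·2H2O (6 mol%), THF, −15 °C
Reagents that add atoms: none
Why: Amine-catalysed deprotonative alumination gives the alkynyl(diisobutyl)aluminium, which transfers its alkynyl group in the same NHC–copper-catalysed SN2' allylic substitution, and the mirror-image ligand ent-L delivers it to the opposite alkene face so that the quaternary centre is (S).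

Step 9
Reactants: 15 trimethyl[(3S,6E)-3-ethenyl-3,7,11-trimethyldodeca-6,10-dien-1-yn-1-yl]silane
Product: 16 (3S,6E)-3-ethenyl-3,7,11-trimethyldodeca-6,10-dien-1-yne
Conditions: K2CO3 (cat.), MeOH, rt
Reagents that add atoms: none
Why: Carbonate-catalysed methanolysis of the C(sp)–Si bond (protodesilylation) is selective for the alkynylsilane and cannot affect the quaternary centre, which has no acidic hydrogen.

Step 10
Reactants: 16 (3S,6E)-3-ethenyl-3,7,11-trimethyldodeca-6,10-dien-1-yne
Product: 19 triisopropyl{[(3S,6E)-3-ethenyl-3,7,11-trimethyldodeca-6,10-dien-1-yn-1-yl]oxy}silane, via lithium acetylide 17 (not isolated), via lithium ynolate 18 (not isolated)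
Conditions: n-BuLi, THF, −78 °C; t-BuOOLi (t-BuOOH + LiN(SiMe3)2), −78 → 0 °C; i-Pr3SiOTf, −78 °C
Reagents that add atoms: tert-butyl hydroperoxide, CC(C)(C)OO; triisopropylsilyl trifluoromethanesulfonate, CC(C)[Si](OS(=O)(=O)C(F)(F)F)(C(C)C)C(C)C
Why: Oxidation of the lithium acetylide by lithium tert-butyl peroxide (electrophilic oxygen transfer with loss of tert-butoxide) gives the lithium ynolate, which the bulky silyl triflate traps on oxygen as the silyl ynol ether, the unpolarised alkenes being inert to the peroxide anion.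

Step 11
Reactants: 12 3-({2,2-di-tert-butyl-6-[(3R,6E)-3,7,11-trimethyldodeca-1,6,10-trien-3-yl]-1,3,2-benzodioxasilol-4-yl}oxy)-2H-pyran-2-one; 19 triisopropyl{[(3S,6E)-3-ethenyl-3,7,11-trimethyldodeca-6,10-dien-1-yn-1-yl]oxy}silane
Product: 21 2,2-di-tert-butyl-4-{2-(triisopropylsilyloxy)-3-[(3S,6E)-3,7,11-trimethyldodeca-1,6,10-trien-3-yl]phenoxy}-6-[(3R,6E)-3,7,11-trimethyldodeca-1,6,10-trien-3-yl]-1,3,2-benzodioxasilole, via bridged bicyclic lactone 20 (not isolated)
Conditions: AgNTf2 (10 mol%), 2,6-di-tert-butylpyridine (20 mol%), 4 Å MS, CH2Cl2, 0 °C → rt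
Reagents that add atoms: none
Why: Silver triflimide promotes an asynchronous inverse-demand [4+2] addition in which the nucleophilic β-carbon of the silyl ynol ether, the one carrying the quaternary group, bonds to pyrone C6 and the resulting silylketenium carbon closes onto C3 to give the 2-oxabicyclo[2.2.2]octadienone 20. Retro-[4+2] loss of CO2 from 20 is irreversible and aromatises the new ring, so ring B is closed by a two-bond intermolecular [4+2] annulation (ring B bonds C1–C2 and C3–C4) followed by cycloreversion, not by cyclisation of a tethered chain. The closest known reaction type is the Diels–Alder/retro-Diels–Alder benzannulation of 2-pyrones with ynamines, ynol ethers and siloxyalkynes. No stereocentre is created in the product: the bridgeheads of 20 disappear with CO2 so both of its diastereomers converge, and the two quaternary centres carry no hydrogen and are not touched. The step needs regioselectivity, which should be secured by the polarisation of the ynol ether matched with the vinylogous acceptor carbon C6, by the aryloxy group on C3 making C4 a poorer acceptor (disfavouring attack there and cyclobutene formation), and by the quaternary group avoiding the substituted C3 terminus. It also needs chemoselectivity over six isolated alkenes, which are unpolarised and are protected from adventitious acid by the hindered pyridine.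

Step 12
Reactants: 21 2,2-di-tert-butyl-4-{2-(triisopropylsilyloxy)-3-[(3S,6E)-3,7,11-trimethyldodeca-1,6,10-trien-3-yl]phenoxy}-6-[(3R,6E)-3,7,11-trimethyldodeca-1,6,10-trien-3-yl]-1,3,2-benzodioxasilole
Product: 22 3-{2-hydroxy-3-[(3S,6E)-3,7,11-trimethyldodeca-1,6,10-trien-3-yl]phenoxy}-5-[(3R,6E)-3,7,11-trimethyldodeca-1,6,10-trien-3-yl]benzene-1,2-diol
Conditions: TBAF, AcOH, THF (degassed), 0 °C → rt
Reagents that add atoms: none
Why: Fluoride-mediated desilylation cleaves both Si–O bonds of the silylene and the aryl triisopropylsilyl ether in one operation, and the acetic acid buffer with exclusion of air should protect the free catechol from oxidation and the polyene from acid or base.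

**Compound list**
1 | (2E,6E)-farnesol | CC(C)=CCC/C(C)=C/CC/C(C)=C/CO | starting material
2 | (2E,6E)-farnesyl diethyl phosphate | CC(C)=CCC/C(C)=C/CC/C(C)=C/COP(=O)(OCC)OCC | intermediate
3 | 5-bromo-1,2,3-trimethoxybenzene | COc1cc(Br)cc(OC)c1OC | starting material
4 | 5-bromobenzene-1,2,3-triol | Oc1cc(Br)cc(O)c1O | intermediate
5 | 5-bromo-1,2,3-tris(tert-butyldimethylsilyloxy)benzene | CC(C)(C)[Si](C)(C)Oc1cc(Br)cc(O[Si](C)(C)C(C)(C)C)c1O[Si](C)(C)C(C)(C)C | intermediate
6 | 3,4,5-tris(tert-butyldimethylsilyloxy)phenyllithium | [Li]c1cc(O[Si](C)(C)C(C)(C)C)c(O[Si](C)(C)C(C)(C)C)c(O[Si](C)(C)C(C)(C)C)c1 | intermediate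
7 | diethyl[3,4,5-tris(tert-butyldimethylsilyloxy)phenyl]aluminium | CC[Al](CC)c1cc(O[Si](C)(C)C(C)(C)C)c(O[Si](C)(C)C(C)(C)C)c(O[Si](C)(C)C(C)(C)C)c1 | intermediate
8 | 1,2,3-tris(tert-butyldimethylsilyloxy)-5-[(3R,6E)-3,7,11-trimethyldodeca-1,6,10-trien-3-yl]benzene | C=C[C@@](C)(CC/C=C(\C)CCC=C(C)C)c1cc(O[Si](C)(C)C(C)(C)C)c(O[Si](C)(C)C(C)(C)C)c(O[Si](C)(C)C(C)(C)C)c1 | intermediate
9 | 5-[(3R,6E)-3,7,11-trimethyldodeca-1,6,10-trien-3-yl]benzene-1,2,3-triol | C=C[C@@](C)(CC/C=C(\C)CCC=C(C)C)c1cc(O)c(O)c(O)c1 | intermediate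
10 | 2,2-di-tert-butyl-6-[(3R,6E)-3,7,11-trimethyldodeca-1,6,10-trien-3-yl]-1,3,2-benzodioxasilol-4-ol | C=C[C@@](C)(CC/C=C(\C)CCC=C(C)C)c1cc2O[Si](C(C)(C)C)(C(C)(C)C)Oc2c(O)c1 | intermediate
11 | 3-bromo-2H-pyran-2-one | O=C1OC=CC=C1Br | starting material
12 | 3-({2,2-di-tert-butyl-6-[(3R,6E)-3,7,11-trimethyldodeca-1,6,10-trien-3-yl]-1,3,2-benzodioxasilol-4-yl}oxy)-2H-pyran-2-one | C=C[C@@](C)(CC/C=C(\C)CCC=C(C)C)c1cc2O[Si](C(C)(C)C)(C(C)(C)C)Oc2c(OC3=CC=COC3=O)c1 | intermediate
13 | trimethylsilylacetylene | C#C[Si](C)(C)C | starting material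
14 | diisobutyl[(trimethylsilyl)ethynyl]aluminium | CC(C)C[Al](CC(C)C)C#C[Si](C)(C)C | intermediate
15 | trimethyl[(3S,6E)-3-ethenyl-3,7,11-trimethyldodeca-6,10-dien-1-yn-1-yl]silane | C[Si](C)(C)C#C[C@](C)(C=C)CC/C=C(\C)CCC=C(C)C | intermediate
16 | (3S,6E)-3-ethenyl-3,7,11-trimethyldodeca-6,10-dien-1-yne | C#C[C@](C)(C=C)CC/C=C(\C)CCC=C(C)C | intermediate
17 | lithium acetylide of 16 | [Li]C#C[C@](C)(C=C)CC/C=C(\C)CCC=C(C)C | intermediate
18 | lithium (3S,6E)-3-ethenyl-3,7,11-trimethyldodeca-6,10-dien-1-yn-1-olate | [Li]OC#C[C@](C)(C=C)CC/C=C(\C)CCC=C(C)C | intermediate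
19 | triisopropyl{[(3S,6E)-3-ethenyl-3,7,11-trimethyldodeca-6,10-dien-1-yn-1-yl]oxy}silane | CC(C)[Si](C(C)C)(C(C)C)OC#C[C@](C)(C=C)CC/C=C(\C)CCC=C(C)C | intermediate
20 | 2-oxabicyclo[2.2.2]octa-5,7-dien-3-one adduct: ring A aryloxy on bridgehead C4, triisopropylsilyloxy on C5, (S) side chain on C6, either bridgehead configuration | C=C[C@@](C)(CC/C=C(\C)CCC=C(C)C)c1cc2O[Si](C(C)(C)C)(C(C)(C)C)Oc2c(OC34C=CC(OC3=O)C(=C4O[Si](C(C)C)(C(C)C)C(C)C)[C@](C)(C=C)CC/C=C(\C)CCC=C(C)C)c1 | intermediate
21 | 2,2-di-tert-butyl-4-{2-(triisopropylsilyloxy)-3-[(3S,6E)-3,7,11-trimethyldodeca-1,6,10-trien-3-yl]phenoxy}-6-[(3R,6E)-3,7,11-trimethyldodeca-1,6,10-trien-3-yl]-1,3,2-benzodioxasilole | C=C[C@@](C)(CC/C=C(\C)CCC=C(C)C)c1cc2O[Si](C(C)(C)C)(C(C)(C)C)Oc2c(Oc3cccc([C@](C)(C=C)CC/C=C(\C)CCC=C(C)C)c3O[Si](C(C)C)(C(C)C)C(C)C)c1 | intermediate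
22 | 3-{2-hydroxy-3-[(3S,6E)-3,7,11-trimethyldodeca-1,6,10-trien-3-yl]phenoxy}-5-[(3R,6E)-3,7,11-trimethyldodeca-1,6,10-trien-3-yl]benzene-1,2-diol (CNP0325484.1) | C=C[C@@](C)(CC/C=C(\C)CCC=C(C)C)c1cc(O)c(O)c(Oc2cccc([C@](C)(C=C)CC/C=C(\C)CCC=C(C)C)c2O)c1 | target

**Step count**
Total: 12 steps. Longest linear sequence: 8 steps (steps 2, 3, 4, 5, 6, 7, 11, 12, from 5-bromo-1,2,3-trimethoxybenzene).

**Steps most likely to fail**

1. Step 11. The cycloaddition may not start, because the aryloxy donor makes the pyrone a weaker acceptor and the reacting alkyne carbon is flanked by a quaternary centre. The ynol ether may instead isomerise to the silylketene or be protonated, or closure may take place across C3/C4 to give a cyclobutene. The fallback keeps the same ring construction but lowers the pyrone LUMO with a removable bromine. It sets out from phenol 10, which is coupled under the step 7 conditions with 3,5-dibromo-2H-pyran-2-one (O=C1OC=C(Br)C=C1Br); its C3 bromide, α to the carbonyl, is the one expected to enter oxidative addition first. This gives 5-bromo-3-({2,2-di-tert-butyl-6-[(3R,6E)-3,7,11-trimethyldodeca-1,6,10-trien-3-yl]-1,3,2-benzodioxasilol-4-yl}oxy)-2H-pyran-2-one F1. The more electron-poor diene F1 should take up alkyne 19 under the silver conditions or on mild heating (toluene, 80 °C) with the same orientation, giving the ring B C5-bromo analogue of 21, F2. Bromine–lithium exchange (t-BuLi, THF, −78 °C), which cannot trigger silyl migration because no silyloxy group is ortho to the bromine, followed by a MeOH quench returns to 21.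

2. Step 7. The phenoxide or the base may open the pyrone ring by conjugate attack at C6, the pyranyl–palladium intermediate may be diverted into Heck arylation of a vinyl group, or C–O reductive elimination may be too slow with the ortho-silyloxy phenol. The fallback reverses the polarity so that the pyrone supplies the ether oxygen. It sets out from 10: Tf2O, pyridine, CH2Cl2, 0 °C gives the aryl triflate 2,2-di-tert-butyl-6-[(3R,6E)-3,7,11-trimethyldodeca-1,6,10-trien-3-yl]-1,3,2-benzodioxasilol-4-yl trifluoromethanesulfonate F3. Miyaura borylation (B2pin2, PdCl2(dppf), KOAc, dioxane, 80 °C) gives the pinacol boronate F4. Chan–Lam O-arylation of commercial 3-hydroxy-2H-pyran-2-one with F4 (Cu(OAc)2, pyridine, B(OH)3, 4 Å MS, MeCN, air, rt → 50 °C) comes back to the route at 12.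

3. Step 8. Hydroalumination of the silylalkyne may compete with deprotonative alumination, and alkynyl transfer may suffer erosion of SN2' or facial selectivity. The fallback delivers the carbon as a boron-stabilised C1 nucleophile and homologates it to the alkyne. It sets out from 2: NHC–copper-catalysed SN2' substitution with bis(pinacolboryl)methane (CH2(Bpin)2, NaOMe, CuCl, imidazolinium salt enantiomer chosen for the (S) product, THF, rt) gives 2-[(2S,5E)-2-ethenyl-2,6,10-trimethylundeca-5,9-dien-1-yl]-4,4,5,5-tetramethyl-1,3,2-dioxaborolane F5. Oxidation (NaBO3·4H2O, THF/H2O, rt) gives (2S,5E)-2-ethenyl-2,6,10-trimethylundeca-5,9-dien-1-ol F6. Dess–Martin periodinane with NaHCO3 in CH2Cl2 gives (2S,5E)-2-ethenyl-2,6,10-trimethylundeca-5,9-dienal F7, which has no α-hydrogen and cannot epimerise. Ohira–Bestmann homologation (dimethyl (1-diazo-2-oxopropyl)phosphonate, K2CO3, MeOH, rt) comes back to the route at 16, and step 10 follows.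

**Further compounds**
F1 | step 11 | 5-bromo-3-({2,2-di-tert-butyl-6-[(3R,6E)-3,7,11-trimethyldodeca-1,6,10-trien-3-yl]-1,3,2-benzodioxasilol-4-yl}oxy)-2H-pyran-2-one | C=C[C@@](C)(CC/C=C(\C)CCC=C(C)C)c1cc2O[Si](C(C)(C)C)(C(C)(C)C)Oc2c(OC3=CC(Br)=COC3=O)c1
F2 | step 11 | 4-{5-bromo-2-(triisopropylsilyloxy)-3-[(3S,6E)-3,7,11-trimethyldodeca-1,6,10-trien-3-yl]phenoxy}-2,2-di-tert-butyl-6-[(3R,6E)-3,7,11-trimethyldodeca-1,6,10-trien-3-yl]-1,3,2-benzodioxasilole | C=C[C@@](C)(CC/C=C(\C)CCC=C(C)C)c1cc2O[Si](C(C)(C)C)(C(C)(C)C)Oc2c(Oc3cc(Br)cc([C@](C)(C=C)CC/C=C(\C)CCC=C(C)C)c3O[Si](C(C)C)(C(C)C)C(C)C)c1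
F3 | step 7 | 2,2-di-tert-butyl-6-[(3R,6E)-3,7,11-trimethyldodeca-1,6,10-trien-3-yl]-1,3,2-benzodioxasilol-4-yl trifluoromethanesulfonate | C=C[C@@](C)(CC/C=C(\C)CCC=C(C)C)c1cc2O[Si](C(C)(C)C)(C(C)(C)C)Oc2c(OS(=O)(=O)C(F)(F)F)c1
F4 | step 7 | 2,2-di-tert-butyl-4-(4,4,5,5-tetramethyl-1,3,2-dioxaborolan-2-yl)-6-[(3R,6E)-3,7,11-trimethyldodeca-1,6,10-trien-3-yl]-1,3,2-benzodioxasilole | C=C[C@@](C)(CC/C=C(\C)CCC=C(C)C)c1cc2O[Si](C(C)(C)C)(C(C)(C)C)Oc2c(B3OC(C)(C)C(C)(C)O3)c1
F5 | step 8 | 2-[(2S,5E)-2-ethenyl-2,6,10-trimethylundeca-5,9-dien-1-yl]-4,4,5,5-tetramethyl-1,3,2-dioxaborolane | CC1(C)OB(C[C@](C)(C=C)CC/C=C(\C)CCC=C(C)C)OC1(C)C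
F6 | step 8 | (2S,5E)-2-ethenyl-2,6,10-trimethylundeca-5,9-dien-1-ol | OC[C@](C)(C=C)CC/C=C(\C)CCC=C(C)C
F7 | step 8 | (2S,5E)-2-ethenyl-2,6,10-trimethylundeca-5,9-dienal | O=C[C@](C)(C=C)CC/C=C(\C)CCC=C(C)C
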